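## Retrosynthetic overview

1. The target is fisetinidol-(4alpha-8)-6-methylcatechin (upper unit rings A, B, C; lower unit rings D, E, F). The end game is cleavage of one pivalate and hydrogenolysis of seven benzyl ethers on a protected dimer.
2. Key disconnection: C2-C3 of ring C and C4 (ring C)-C8 (ring D) are cut together. This gives an open-chain aryl ether (rings A and B, no ring C, no fixed stereocentre) and the 6-methylcatechin tetrabenzyl ether.
3. Enabling feature: O1 and the 4'-oxygen of ring B stabilise a cation at C2. The 7-oxygen of ring A (para to C4a) stabilises a cation at C4, so C3 of a C3=C4 enol ester is the nucleophilic end. The 6-methyl group leaves C8 as the only free carbon of ring D.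
4. The open-chain ether comes from two benzaldehydes (acyloxy acetal at O1-C2, boron-Wittig olefination, copper-mediated C3-O bond). The monomer comes from (+)-catechin (bromine block at C8, iodination and Negishi methylation at C6, removal of bromine).
5. Ring order: rings A, B, D, E and F are bought. Ring C is the only ring that is built, and it is built last.

Key step: step 10

Assumption: precedent does not fix the sense of induction of the chiral acid in step 10. The acid enantiomer that favours the (2R) ion pair is the one meant.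

## Route

Step 1
Reactants: 1 (+)-catechin
Product: 2 5,7,3',4'-tetra-O-benzyl-(+)-catechin
Conditions: BnBr (4.4 equiv), K2CO3, DMF, 0 °C to rt
Reagents that add atoms: benzyl bromide, BrCc1ccccc1
Why: Williamson ether synthesis: carbonate deprotonates only the four phenols, so the secondary 3-OH stays free and no stereocentre is touched.

Step 2
Reactants: 2 5,7,3',4'-tetra-O-benzyl-(+)-catechin
Product: 3 8-bromo-5,7,3',4'-tetra-O-benzylcatechin
Conditions: NBS (1.0 equiv), CH2Cl2, -78 °C to rt
Reagents that add atoms: N-bromosuccinimide, O=C1CCC(=O)N1Br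
Why: Electrophilic aromatic bromination: C8 is the most reactive carbon of ring D in benzylated catechins, so one equivalent of NBS puts a removable block on the later coupling site.

Step 3
Reactants: 3 8-bromo-5,7,3',4'-tetra-O-benzylcatechin
Product: 4 8-bromo-6-iodo-5,7,3',4'-tetra-O-benzylcatechin
Conditions: NIS (1.1 equiv), CH2Cl2/MeCN, 0 °C to rt, dark
Reagents that add atoms: N-iodosuccinimide, O=C1CCC(=O)N1I
Why: Electrophilic aromatic iodination: with C8 blocked, C6 is the only free carbon of the trioxygenated ring D, which is far more electron-rich than ring E or the benzyl groups.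

Step 4
Reactants: 4 8-bromo-6-iodo-5,7,3',4'-tetra-O-benzylcatechin
Product: 5 8-bromo-6-methyl-5,7,3',4'-tetra-O-benzylcatechin
Conditions: MeZnCl (3 equiv), Pd(OAc)2 (5 mol %), SPhos (10 mol %), THF, 40 °C
Reagents that add atoms: methylzinc chloride, C[Zn]Cl
Why: Negishi coupling: zerovalent palladium inserts into the C-I bond much faster than into the C-Br bond, so the methyl group enters at C6 only (the excess reagent covers the free 3-OH).

Step 5
Reactants: 5 8-bromo-6-methyl-5,7,3',4'-tetra-O-benzylcatechin
Product: 7 6-methyl-5,7,3',4'-tetra-O-benzylcatechin, via dilithio species 6 (not isolated)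
Conditions: n-BuLi (2.1 equiv), THF, -78 °C; then MeOH
Reagents that add atoms: none
Why: Bromine-lithium exchange followed by protonation: the first equivalent forms the 3-alkoxide, the second exchanges the aryl bromide faster than it attacks benzyl ethers at this temperature, and methanol frees C8-H.

Step 6
Reactants: 8 3,4-bis(benzyloxy)benzaldehyde
Product: 9 [3,4-bis(benzyloxy)phenyl](chloro)methyl pivalate (racemic)
Conditions: PivCl (1.1 equiv), ZnCl2 (2 mol %), CH2Cl2, -10 °C to rt, used crude
Reagents that add atoms: pivaloyl chloride, CC(C)(C)C(=O)Cl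
Why: Lewis-acid-catalysed addition of an acyl chloride across the aldehyde C=O (alpha-chloroalkyl ester formation); the new centre, the later C2, is racemic and is flattened in step 10.

Step 7
Reactants: 10 4-(benzyloxy)-2-hydroxybenzaldehyde; 9 [3,4-bis(benzyloxy)phenyl](chloro)methyl pivalate
Product: 11 4-(benzyloxy)-2-{[3,4-bis(benzyloxy)phenyl](pivaloyloxy)methoxy}benzaldehyde (racemic)
Conditions: Cs2CO3 (1.2 equiv), MeCN, 0 °C
Reagents that add atoms: none
Why: O-alkylation of a phenoxide by an alpha-chloroalkyl pivalate, the chemistry of pivaloyloxymethyl ethers: the bulky pivalate disfavours acyl transfer, and the O1-C2 bond is made with a carboxylate, a better leaving group than the aryloxide, on C2.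

Step 8
Reactants: 11 4-(benzyloxy)-2-{[3,4-bis(benzyloxy)phenyl](pivaloyloxy)methoxy}benzaldehyde
Product: 12 (E)-alkenyl pinacol boronate of 11 (aldehyde carbon = C4, boron-bearing carbon = C3)
Conditions: CH2(Bpin)2, LiTMP, THF, 0 °C; then 11, -78 °C to rt
Reagents that add atoms: bis(pinacolatoboryl)methane, C(B1OC(C)(C)C(C)(C)O1)B1OC(C)(C)C(C)(C)O1
Why: Boron-Wittig olefination: the lithiated geminal diboronate adds to the aldehyde only, and syn elimination of the boron-oxygen pair gives the E-alkenylboronate that carries C3.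

Step 9
Reactants: 12 (E)-alkenyl pinacol boronate
Product: 13 (E)-2-[4-(benzyloxy)-2-{[3,4-bis(benzyloxy)phenyl](pivaloyloxy)methoxy}phenyl]vinyl pivalate
Conditions: Cu(O2CCMe3)2 (2.2 equiv), Et3N, 4 Å MS, MeCN, 40 °C
Reagents that add atoms: copper dipivalate, CC(C)(C)C(=O)[O-].CC(C)(C)C(=O)[O-].[Cu+2]
Why: Chan-Lam-type oxidative C-O coupling of an alkenylboron compound with a copper carboxylate: transmetalation and reductive elimination from trivalent copper keep the E geometry, which later sets the 2,3-trans relation.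

Step 10
Reactants: 13 (E)-enol pivalate acyloxy acetal; 7 6-methyl-5,7,3',4'-tetra-O-benzylcatechin
Product: 17 hepta-O-benzyl-3-O-pivaloylfisetinidol-(4alpha-8)-6-methylcatechin, via oxocarbenium ion 14 (not isolated), via dioxolenium ion 15 (not isolated), via trans-dipivalate 16 (not isolated)
Conditions: imidodiphosphorimidate acid (IDPi, 3,3'-diaryl-BINOL backbone, N-triflyl; 5 mol %; the enantiomer that delivers the (2R) flavan 16), 4 Å MS, CH2Cl2, -60 °C until 13 is consumed; then 7 (1.05 equiv), TMSOTf (10 mol %), -78 to -40 °C; Et3N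
Reagents that add atoms: none
Why: Proposed new method: the chiral acid ionises the acyloxy acetal of 13 to the E-oxocarbenium ion 14, C3 of the E-enol pivalate attacks C2 in a cation-olefin (Prins) closure, the C4 benzylic cation is held by the C3 pivalate as dioxolenium ion 15 and opened by pivalic acid to 16, and TMSOTf then re-forms 15 so that C8 of 7 attacks C4 in a Friedel-Crafts step that copies the flavan-4-yl cation coupling of proanthocyanidin biosynthesis. The closest known reaction types are the Prins-Friedel-Crafts three-component reaction, the Prins cyclisation of alpha-acyloxy ethers, the catalytic asymmetric Prins cyclisation with confined imidodiphosphorimidate acids and the Lewis-acid coupling of 4-acyloxyflavan-3-yl esters with benzylated catechins; new are an enol ester that reacts at its oxygen-bearing carbon and an aryl oxocarbenium ion under control of a chiral anion. Ring C closes 6-endo-trig at the C3=C4 bond with the C2=O1 bond inside the forming ring, through a half-chair, and the temporary dioxolenium ring closes 5-exo at the C4 cation. C2 and C3 are set together: E-oxocarbenium and E-alkene place ring B and the pivalate pseudo-equatorial (2,3-trans), and the chiral counter-anion of the contact ion pair chooses which pair of faces meets (2R,3S); C4 is set by the cis-fused dioxolenium ring, which covers the face of O3 so that ring D enters anti (3,4-trans, 4S). The step needs C3 and not C4 as nucleophilic carbon (6-endo against 5-exo closure to a dihydrobenzofuran), secured by the 7-benzyloxy group para to C4a, which turns C4 into a para-alkoxybenzyl cation, and by the acyl group, which damps the enol oxygen; it needs one arene site, secured by the 6-methyl group that leaves only C8 free on ring D; and it needs closure before capture of 14 by the arene, secured by adding 7 only after 13 is consumed.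

Step 11
Reactants: 17 hepta-O-benzyl-3-O-pivaloylfisetinidol-(4alpha-8)-6-methylcatechin
Product: 18 hepta-O-benzylfisetinidol-(4alpha-8)-6-methylcatechin (both 3-OH groups free)
Conditions: LiAlH4, THF, 0 °C to rt; aqueous work-up
Reagents that add atoms: none
Why: Hydride cleavage of the hindered ester: LiAlH4 reduces the pivalate to neopentyl alcohol without touching benzyl ethers, the interflavan bond or any stereocentre.

Step 12
Reactants: 18 hepta-O-benzylfisetinidol-(4alpha-8)-6-methylcatechin
Product: 19 fisetinidol-(4alpha-8)-6-methylcatechin (target)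
Conditions: H2 (1 atm), Pd(OH)2/C, THF/MeOH/H2O, rt
Reagents that add atoms: none
Why: Catalytic hydrogenolysis of the seven benzyl ethers under neutral conditions, the standard last step for benzylated proanthocyanidins, leaves the acid-labile C4-C8 bond and all five stereocentres intact.

## Compound list

1 | (+)-catechin, (2R,3S)-2-(3,4-dihydroxyphenyl)chromane-3,5,7-triol | Oc1cc(O)c2c(c1)O[C@H](c1ccc(O)c(O)c1)[C@@H](O)C2 | starting material
2 | (2R,3S)-5,7,3',4'-tetra-O-benzylcatechin | O(Cc1ccccc1)c1cc(OCc2ccccc2)c2c(c1)O[C@H](c1ccc(OCc3ccccc3)c(OCc3ccccc3)c1)[C@@H](O)C2 | intermediate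
3 | (2R,3S)-8-bromo-5,7,3',4'-tetra-O-benzylcatechin | O(Cc1ccccc1)c1cc(OCc2ccccc2)c2c(c1Br)O[C@H](c1ccc(OCc3ccccc3)c(OCc3ccccc3)c1)[C@@H](O)C2 | intermediate
4 | (2R,3S)-8-bromo-6-iodo-5,7,3',4'-tetra-O-benzylcatechin | O(Cc1ccccc1)c1c(I)c(OCc2ccccc2)c2c(c1Br)O[C@H](c1ccc(OCc3ccccc3)c(OCc3ccccc3)c1)[C@@H](O)C2 | intermediate
5 | (2R,3S)-8-bromo-6-methyl-5,7,3',4'-tetra-O-benzylcatechin | O(Cc1ccccc1)c1c(C)c(OCc2ccccc2)c2c(c1Br)O[C@H](c1ccc(OCc3ccccc3)c(OCc3ccccc3)c1)[C@@H](O)C2 | intermediate
6 | 8-lithio-6-methyl-5,7,3',4'-tetra-O-benzylcatechin lithium 3-alkoxide | O(Cc1ccccc1)c1c(C)c(OCc2ccccc2)c2c(c1[Li])O[C@H](c1ccc(OCc3ccccc3)c(OCc3ccccc3)c1)[C@@H](O[Li])C2 | intermediate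
7 | (2R,3S)-6-methyl-5,7,3',4'-tetra-O-benzylcatechin | O(Cc1ccccc1)c1c(C)c(OCc2ccccc2)c2c(c1)O[C@H](c1ccc(OCc3ccccc3)c(OCc3ccccc3)c1)[C@@H](O)C2 | intermediate
8 | 3,4-bis(benzyloxy)benzaldehyde | O=Cc1ccc(OCc2ccccc2)c(OCc2ccccc2)c1 | starting material
9 | [3,4-bis(benzyloxy)phenyl](chloro)methyl pivalate, racemic | CC(C)(C)C(=O)OC(Cl)c1ccc(OCc2ccccc2)c(OCc2ccccc2)c1 | intermediate
10 | 4-(benzyloxy)-2-hydroxybenzaldehyde | O=Cc1ccc(OCc2ccccc2)cc1O | starting material
11 | 4-(benzyloxy)-2-{[3,4-bis(benzyloxy)phenyl](pivaloyloxy)methoxy}benzaldehyde, racemic at the acetal carbon | O=Cc1ccc(OCc2ccccc2)cc1OC(OC(=O)C(C)(C)C)c1ccc(OCc2ccccc2)c(OCc2ccccc2)c1 | intermediate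
12 | (E)-2-aryl-vinyl pinacol boronate derived from 11, racemic at the acetal carbon | CC1(C)OB(/C=C/c2ccc(OCc3ccccc3)cc2OC(OC(=O)C(C)(C)C)c2ccc(OCc3ccccc3)c(OCc3ccccc3)c2)OC1(C)C | intermediate
13 | (E)-2-[4-(benzyloxy)-2-{[3,4-bis(benzyloxy)phenyl](pivaloyloxy)methoxy}phenyl]vinyl pivalate, racemic at the acetal carbon | CC(C)(C)C(=O)O/C=C/c1ccc(OCc2ccccc2)cc1OC(OC(=O)C(C)(C)C)c1ccc(OCc2ccccc2)c(OCc2ccccc2)c1 | intermediate
14 | E-aryl oxocarbenium ion formed from 13 by loss of pivalate from C2 | CC(C)(C)C(=O)O/C=C/c1ccc(OCc2ccccc2)cc1/[O+]=C/c1ccc(OCc2ccccc2)c(OCc2ccccc2)c1 | intermediate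
15 | closed (2R)-2,3-trans flavan with a cis-fused 2-tert-butyl-1,3-dioxolan-2-ylium ring across C3 and C4 | CC(C)(C)C1=[O+][C@H]2c3ccc(OCc4ccccc4)cc3O[C@H](c3ccc(OCc4ccccc4)c(OCc4ccccc4)c3)[C@H]2O1 | intermediate
16 | (2R)-2,3-trans-3,4-trans-7,3',4'-tri-O-benzylflavan-3,4-diyl dipivalate | CC(C)(C)C(=O)O[C@@H]1c2ccc(OCc3ccccc3)cc2O[C@H](c2ccc(OCc3ccccc3)c(OCc3ccccc3)c2)[C@H]1OC(=O)C(C)(C)C | intermediate
17 | hepta-O-benzyl-3-O-pivaloylfisetinidol-(4alpha-8)-6-methylcatechin, upper unit 2R,3S,4S, lower unit 2R,3S | Cc1c(OCc2ccccc2)c2c(c([C@@H]3c4ccc(OCc5ccccc5)cc4O[C@H](c4ccc(OCc5ccccc5)c(OCc5ccccc5)c4)[C@H]3OC(=O)C(C)(C)C)c1OCc1ccccc1)O[C@H](c1ccc(OCc3ccccc3)c(OCc3ccccc3)c1)[C@@H](O)C2 | intermediate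
18 | hepta-O-benzylfisetinidol-(4alpha-8)-6-methylcatechin, upper unit 2R,3S,4S, lower unit 2R,3S | Cc1c(OCc2ccccc2)c2c(c([C@@H]3c4ccc(OCc5ccccc5)cc4O[C@H](c4ccc(OCc5ccccc5)c(OCc5ccccc5)c4)[C@H]3O)c1OCc1ccccc1)O[C@H](c1ccc(OCc3ccccc3)c(OCc3ccccc3)c1)[C@@H](O)C2 | intermediate
19 | fisetinidol-(4alpha-8)-6-methylcatechin, (2R,3S,4S)-2-(3,4-dihydroxyphenyl)-4-[(2R,3S)-2-(3,4-dihydroxyphenyl)-3,5,7-trihydroxy-6-methylchroman-8-yl]chromane-3,7-diol | Cc1c(O)c2c(c([C@@H]3c4ccc(O)cc4O[C@H](c4ccc(O)c(O)c4)[C@H]3O)c1O)O[C@H](c1ccc(O)c(O)c1)[C@@H](O)C2 | target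

## Step count and risks

Total step count: 12. Longest linear sequence: 8 steps (steps 1 to 5, then 10 to 12).

**1. Step 10**
- What may go wrong: slow attack of the oxygen-bearing alkene carbon, competing 5-exo closure, or weak facial control by the counter-anion.
- The fallback sets out from 12 and comes back at 17.
- The alkenylboronate 12 itself is closed with BF3·OEt2 (CH2Cl2, -78 °C). The boron-bearing C3 attacks the oxocarbenium carbon C2 at its ipso position and boron is then lost. This is the known reaction type of alkenylboron additions to acetals and of vinyl-metal-terminated Prins cyclisations. It gives racemic 7,3',4'-tri-O-benzylflav-3-ene F1, still by C2-C3 ring closure.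
- Dihydroxylation with OsO4/NMO anti to ring B, known for flav-3-enes, gives the racemic 2,3-trans-3,4-cis-flavan-3,4-diol F2.
- PivCl, DMAP and pyridine give the racemic 3,4-cis-dipivalate F3.
- With TMSOTf and 7, F3 ionises to the dioxolenium ion and couples as in the second stage of step 10.
- Since 7 is enantiopure, the two dimers are diastereomers. 17 is separated by chromatography at the price of half of the upper fragment.

**2. Step 7**
- What may go wrong: acyl transfer from the chloro ester to the phenoxide, or ionisation and hydrolysis of the acyloxy acetal here and during steps 8 and 9.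
- The fallback sets out from 10 and comes back at 16.
- Phenol 10 is alkylated with commercial 3,4-bis(benzyloxy)benzyl chloride (K2CO3, DMF) to the robust 4-(benzyloxy)-2-{[3,4-bis(benzyloxy)benzyl]oxy}benzaldehyde F4.
- Boron-Wittig olefination as in step 8 gives the (E)-alkenyl pinacol boronate F5. Copper-mediated acyloxylation as in step 9 gives the (E)-enol pivalate benzyl ether F6.
- The C2 cation is then made by oxidative C-H cleavage with DDQ (pivalic acid, 2,6-dichloropyridine, the chiral acid of step 10 as the enantiomer that furnishes 16, CH2Cl2, -40 °C). This is the reaction type of DDQ-induced cyclisations of electron-rich benzylic ethers onto enol esters. The 3,4-dialkoxybenzyl position is the most easily oxidised one.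
- Closure and capture by pivalic acid give 16. The hydroquinone is filtered off before 7 and TMSOTf are added.

**3. Step 9**
- What may go wrong: protodeboronation, or loss of the acyloxy acetal on the Lewis-acidic copper salt.
- The fallback sets out from 12 and comes back at 13.
- 12 is oxidised with NaBO3·4H2O (THF, pH 7 buffer) to the arylacetaldehyde F7.
- F7 is O-acylated through its enolate (Piv2O, Et3N, DMAP, CH2Cl2). The conjugated E enol ester should be favoured, and the Z isomer is removed by chromatography.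

## Further compounds

F1 | step 10 | 7,3',4'-tri-O-benzylflav-3-ene, racemic, one enantiomer drawn | C1=Cc2ccc(OCc3ccccc3)cc2O[C@@H]1c1ccc(OCc2ccccc2)c(OCc2ccccc2)c1
F2 | step 10 | 2,3-trans-3,4-cis-7,3',4'-tri-O-benzylflavan-3,4-diol, racemic, one enantiomer drawn | O[C@H]1c2ccc(OCc3ccccc3)cc2O[C@H](c2ccc(OCc3ccccc3)c(OCc3ccccc3)c2)[C@H]1O
F3 | step 10 | 2,3-trans-3,4-cis-7,3',4'-tri-O-benzylflavan-3,4-diyl dipivalate, racemic, one enantiomer drawn | CC(C)(C)C(=O)O[C@H]1c2ccc(OCc3ccccc3)cc2O[C@H](c2ccc(OCc3ccccc3)c(OCc3ccccc3)c2)[C@H]1OC(=O)C(C)(C)C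
F4 | step 7 | 4-(benzyloxy)-2-{[3,4-bis(benzyloxy)benzyl]oxy}benzaldehyde | O=Cc1ccc(OCc2ccccc2)cc1OCc1ccc(OCc2ccccc2)c(OCc2ccccc2)c1
F5 | step 7 | (E)-alkenyl pinacol boronate derived from F4 | CC1(C)OB(/C=C/c2ccc(OCc3ccccc3)cc2OCc2ccc(OCc3ccccc3)c(OCc3ccccc3)c2)OC1(C)C
F6 | step 7 | (E)-2-[4-(benzyloxy)-2-{[3,4-bis(benzyloxy)benzyl]oxy}phenyl]vinyl pivalate | CC(C)(C)C(=O)O/C=C/c1ccc(OCc2ccccc2)cc1OCc1ccc(OCc2ccccc2)c(OCc2ccccc2)c1
F7 | step 9 | 2-[4-(benzyloxy)-2-{[3,4-bis(benzyloxy)phenyl](pivaloyloxy)methoxy}phenyl]acetaldehyde, racemic at the acetal carbon | O=CCc1ccc(OCc2ccccc2)cc1OC(OC(=O)C(C)(C)C)c1ccc(OCc2ccccc2)c(OCc2ccccc2)c1
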